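**Strategy.** The 1,2-dioxan-3-ol ring is a cyclised γ-hydroperoxy ketone: hemiketal carbon C3 is a masked ketone, and its α-carbon C4 is linked through C5 to the tertiary peroxy carbon C6. The ring is therefore assembled in one operation from three pieces: a β-keto ester radical (C3–C4), the terminal alkene C5=C6 carrying the whole side chain, and dioxygen (O1–O2). The key step joins C4 to C5 and C6 to O1, and the hydroperoxide then closes onto C3. Its precursors are the chiral 2-methyl-1-alkene 8 and keto ester 13, whose tert-butyl ester directs radical formation to C4 and is later lost as CO2; the acetic acid arm is carried as a silyl-protected hydroxyethyl group.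

Key step: step 6

Remark on the chemistry: methyl and the CH2 of the side chain at C6 are too alike in size for any ring-based induction, so the configuration at C6, and with it the C4/C6 relationship, is secured by chromatographic separation after step 7 and not by induction; only C8 (chiral pool) and C3 (anomeric equilibrium) are controlled by the substrate.

Step 1
Reactants: 1 (7-bromoheptyl)benzene; 2 (S)-3-bromo-2-methylpropan-1-ol
Product: 5 (R)-2-methyl-10-phenyldecan-1-ol, via 7-phenylheptylmagnesium bromide 3 (not isolated), via chloromagnesium alkoxide 4 (not isolated)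
Conditions: 1, Mg, THF, 40 °C; separately 2, MeMgCl (1.0 equiv), THF, −20 °C; combine, Li2CuCl4 (3 mol %), −20 °C to rt; dilute HCl work-up
Reagents that add atoms: none
Why: Copper-catalysed Kochi–Schlosser sp3–sp3 coupling of a primary Grignard reagent with a primary bromide, in which the stereocenter of 2 (the future C8) is not at a reacting carbon and is carried unchanged, the descriptor changing from S to R only because the CH2Br arm becomes the lower-ranked alkyl arm.

Step 2
Reactants: 5 (R)-2-methyl-10-phenyldecan-1-ol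
Product: 6 (R)-2-methyl-10-phenyldecyl 4-methylbenzenesulfonate
Conditions: TsCl, Et3N, DMAP (cat.), CH2Cl2, 0 °C to rt
Reagents that add atoms: 4-methylbenzenesulfonyl chloride Cc1ccc(cc1)S(Cl)(=O)=O
Why: Standard tosylation of a primary alcohol, which makes C1 a leaving group without touching the stereocenter.

Step 3
Reactants: 6 (R)-2-methyl-10-phenyldecyl 4-methylbenzenesulfonate; 7 isopropenylmagnesium bromide
Product: 8 (R)-2,4-dimethyl-12-phenyldodec-1-ene
Conditions: 7 (2 equiv), CuI (10 mol %), THF, 0 °C to rt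
Reagents that add atoms: none
Why: Copper-catalysed cross-coupling of an alkenyl Grignard reagent with a primary tosylate installs the isopropenyl unit (future C5, C6 and the C6 methyl) by displacement at CH2, so the neighbouring stereocenter stays R.

Step 4
Reactants: 9 tert-butyl propanoate; 10 3-[(tert-butyldiphenylsilyl)oxy]propanal
Product: 12 tert-butyl 5-[(tert-butyldiphenylsilyl)oxy]-3-hydroxy-2-methylpentanoate (mixture of diastereomers), via lithium enolate 11 (not isolated)
Conditions: LDA, THF, −78 °C; then 10, −78 °C; AcOH quench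
Reagents that add atoms: none
Why: Directed aldol addition of a lithium ester enolate to an aldehyde, where the two new stereocenters need no control because one is oxidised in step 5 and the other becomes the radical centre in step 6.

Step 5
Reactants: 12 tert-butyl 5-[(tert-butyldiphenylsilyl)oxy]-3-hydroxy-2-methylpentanoate
Product: 13 tert-butyl 5-[(tert-butyldiphenylsilyl)oxy]-2-methyl-3-oxopentanoate
Conditions: Dess–Martin periodinane, CH2Cl2, rt
Reagents that add atoms: none
Why: Dess–Martin oxidation of a β-hydroxy ester to the β-keto ester under neutral conditions that spare the silyl ether and the tert-butyl ester, giving a substrate with a single C–H flanked by two carbonyl groups.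

Step 6
Reactants: 8 (R)-2,4-dimethyl-12-phenyldodec-1-ene; 13 tert-butyl 5-[(tert-butyldiphenylsilyl)oxy]-2-methyl-3-oxopentanoate
Product: 15 tert-butyl 3-{2-[(tert-butyldiphenylsilyl)oxy]ethyl}-3-hydroxy-4,6-dimethyl-6-[(2R)-2-methyl-10-phenyldecyl]-1,2-dioxane-4-carboxylate (mixture of isomers at C3, C4 and C6), via hydroperoxy keto ester 14 (not isolated)
Conditions: 13 (2 equiv), Mn(OAc)3·2H2O (0.2 equiv), Mn(OAc)2·4H2O (0.2 equiv), AcOH, dioxygen (1 atm), 23 °C
Reagents that add atoms: dioxygen O=O
Why: Mn(OAc)3 forms the manganese enolate of 13 at its only C–H flanked by two carbonyl groups and oxidises it to an electrophilic α-carbonyl radical that adds to the unsubstituted terminus of alkene 8 (C4–C5 bond), the tertiary C6 radical captures dioxygen (C6–O1 bond), and the peroxyl radical is reduced by divalent manganese to hydroperoxide 14, which regenerates the trivalent oxidant. The closest known reaction type is the Mn(OAc)3-mediated aerobic [2+2+2] peroxycyclisation of 1,3-dicarbonyl compounds with 1,1-disubstituted alkenes to 1,2-dioxan-3-ols. The 1,2-dioxane ring closes by reversible 6-exo-trig addition of the hydroperoxide oxygen O2 to the C3 ketone. C3 is set under thermodynamic control (axial anomeric OH), the quaternary C4 is not controlled and need not be because it is reset in step 7, and C6 arises from dioxygen capture by an acyclic tertiary radical for which no facial bias is claimed, so both C6 epimers are carried on. The step needs site selectivity for the radical, secured by the tert-butyl ester at C4 and by masking the acid arm as a non-activating silyloxyethyl group, and regioselectivity of addition, secured by formation of the tertiary radical; the phenyl ring and benzylic C–H bonds should not be attacked at 23 °C.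

Step 7
Reactants: 15 tert-butyl 3-{2-[(tert-butyldiphenylsilyl)oxy]ethyl}-3-hydroxy-4,6-dimethyl-6-[(2R)-2-methyl-10-phenyldecyl]-1,2-dioxane-4-carboxylate
Product: 17 (3S,4R,6S)-3-{2-[(tert-butyldiphenylsilyl)oxy]ethyl}-4,6-dimethyl-6-[(2R)-2-methyl-10-phenyldecyl]-1,2-dioxan-3-ol, via carboxylic acid 16 (not isolated)
Conditions: TFA/CH2Cl2 (1:4), 0 °C to rt; evaporation; toluene, 50 °C; silica gel chromatography, then HPLC on a chiral stationary phase
Reagents that add atoms: none
Why: Acidolysis of the tert-butyl ester gives β-keto acid 16, whose ring-opened hydroperoxy ketone tautomer decarboxylates through the usual six-membered transition state to an enol, and ketonisation with re-closure on C3 places the hemiketal OH axial and cis to an equatorial 4-methyl group, whereas C4 forms without bias relative to C6, so the (3S,4R,6S) isomer is taken by chromatography (the 4-epimeric series on silica, the quasi-enantiomeric 6-epimeric series on the chiral phase) and the 4-epimer can be returned to the acidic conditions for re-equilibration.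

Step 8
Reactants: 17 (3S,4R,6S)-3-{2-[(tert-butyldiphenylsilyl)oxy]ethyl}-4,6-dimethyl-6-[(2R)-2-methyl-10-phenyldecyl]-1,2-dioxan-3-ol
Product: 18 (3S,4R,6S)-3-(2-hydroxyethyl)-4,6-dimethyl-6-[(2R)-2-methyl-10-phenyldecyl]-1,2-dioxan-3-ol
Conditions: TBAF, AcOH (1:1), THF, 0 °C to rt
Reagents that add atoms: none
Why: Fluoride-mediated cleavage of the primary silyl ether, buffered with acetic acid so that the peroxyhemiketal stays closed and C4, α to the masked ketone, should not epimerise.

Step 9
Reactants: 18 (3S,4R,6S)-3-(2-hydroxyethyl)-4,6-dimethyl-6-[(2R)-2-methyl-10-phenyldecyl]-1,2-dioxan-3-ol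
Product: 19 2-{(3S,4R,6S)-3-hydroxy-4,6-dimethyl-6-[(2R)-2-methyl-10-phenyldecyl]-1,2-dioxan-3-yl}acetic acid
Conditions: TEMPO (0.2 equiv), PhI(OAc)2 (2.5 equiv), MeCN/pH 7 phosphate buffer, rt
Reagents that add atoms: water O
Why: Nitroxyl-catalysed oxidation of the primary alcohol through the aldehyde hydrate to the carboxylic acid under near-neutral conditions that should be tolerated by the O–O bond, the tertiary hemiketal OH and the configured C4.

**Compound list**

1 | (7-bromoheptyl)benzene | BrCCCCCCCc1ccccc1 | starting material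
2 | (S)-3-bromo-2-methylpropan-1-ol | C[C@H](CBr)CO | starting material
3 | 7-phenylheptylmagnesium bromide | Br[Mg]CCCCCCCc1ccccc1 | intermediate (not isolated)
4 | chloromagnesium (S)-3-bromo-2-methylpropan-1-olate | C[C@H](CBr)CO[Mg]Cl | intermediate (not isolated)
5 | (R)-2-methyl-10-phenyldecan-1-ol | C[C@H](CCCCCCCCc1ccccc1)CO | intermediate
6 | (R)-2-methyl-10-phenyldecyl 4-methylbenzenesulfonate | C[C@H](CCCCCCCCc1ccccc1)COS(=O)(=O)c1ccc(C)cc1 | intermediate
7 | isopropenylmagnesium bromide (prop-1-en-2-ylmagnesium bromide) | CC(=C)[Mg]Br | starting material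
8 | (R)-2,4-dimethyl-12-phenyldodec-1-ene | C[C@H](CCCCCCCCc1ccccc1)CC(C)=C | intermediate
9 | tert-butyl propanoate | CCC(=O)OC(C)(C)C | starting material
10 | 3-[(tert-butyldiphenylsilyl)oxy]propanal | O=CCCO[Si](c1ccccc1)(c1ccccc1)C(C)(C)C | starting material
11 | lithium enolate of tert-butyl propanoate | CC=C(O[Li])OC(C)(C)C | intermediate (not isolated)
12 | tert-butyl 5-[(tert-butyldiphenylsilyl)oxy]-3-hydroxy-2-methylpentanoate (diastereomer mixture, racemic) | CC(C(=O)OC(C)(C)C)C(O)CCO[Si](c1ccccc1)(c1ccccc1)C(C)(C)C | intermediate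
13 | tert-butyl 5-[(tert-butyldiphenylsilyl)oxy]-2-methyl-3-oxopentanoate (racemic, labile centre) | CC(C(=O)OC(C)(C)C)C(=O)CCO[Si](c1ccccc1)(c1ccccc1)C(C)(C)C | intermediate
14 | tert-butyl 5-[(tert-butyldiphenylsilyl)oxy]-2-[(4R)-2-hydroperoxy-2,4-dimethyl-12-phenyldodecyl]-2-methyl-3-oxopentanoate (mixture at the two new centres) | C[C@H](CCCCCCCCc1ccccc1)CC(C)(OO)CC(C)(C(=O)OC(C)(C)C)C(=O)CCO[Si](c1ccccc1)(c1ccccc1)C(C)(C)C | intermediate (not isolated)
15 | tert-butyl 3-{2-[(tert-butyldiphenylsilyl)oxy]ethyl}-3-hydroxy-4,6-dimethyl-6-[(2R)-2-methyl-10-phenyldecyl]-1,2-dioxane-4-carboxylate (mixture at C3, C4, C6) | C[C@H](CCCCCCCCc1ccccc1)CC1(C)CC(C)(C(=O)OC(C)(C)C)C(O)(CCO[Si](c2ccccc2)(c2ccccc2)C(C)(C)C)OO1 | intermediate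
16 | 3-{2-[(tert-butyldiphenylsilyl)oxy]ethyl}-3-hydroxy-4,6-dimethyl-6-[(2R)-2-methyl-10-phenyldecyl]-1,2-dioxane-4-carboxylic acid (mixture at C3, C4, C6) | C[C@H](CCCCCCCCc1ccccc1)CC1(C)CC(C)(C(=O)O)C(O)(CCO[Si](c2ccccc2)(c2ccccc2)C(C)(C)C)OO1 | intermediate (not isolated)
17 | (3S,4R,6S)-3-{2-[(tert-butyldiphenylsilyl)oxy]ethyl}-4,6-dimethyl-6-[(2R)-2-methyl-10-phenyldecyl]-1,2-dioxan-3-ol (single isomer after separation) | C[C@H](CCCCCCCCc1ccccc1)C[C@@]1(C)C[C@@H](C)[C@](O)(CCO[Si](c2ccccc2)(c2ccccc2)C(C)(C)C)OO1 | intermediate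
18 | (3S,4R,6S)-3-(2-hydroxyethyl)-4,6-dimethyl-6-[(2R)-2-methyl-10-phenyldecyl]-1,2-dioxan-3-ol | C[C@H](CCCCCCCCc1ccccc1)C[C@@]1(C)C[C@@H](C)[C@](O)(CCO)OO1 | intermediate
19 | 2-{(3S,4R,6S)-3-hydroxy-4,6-dimethyl-6-[(2R)-2-methyl-10-phenyldecyl]-1,2-dioxan-3-yl}acetic acid | C[C@H](CCCCCCCCc1ccccc1)C[C@@]1(C)C[C@@H](C)[C@](O)(CC(=O)O)OO1 | target

**Step count and risks**

Total step count: 9. Longest linear sequence: 7 steps (steps 1, 2, 3, 6, 7, 8, 9).

Steps most likely to fail:

Step 6. The hindered α-methyl manganese enolate radical may be intercepted by dioxygen (α-hydroxylation of 13) faster than it adds to the unactivated alkene, and the alkene may be lost to autoxidation. No facial selectivity at C6 is available either. The fallback forms the C4–C5 and C6–O1 bonds in separate operations. It sets out from tosylate 6 and keto ester 13. Tosylate 6 would be converted with NaI in acetone into [(9R)-10-iodo-9-methyldecyl]benzene F1. Keto ester 13 would be alkylated with 2,3-dibromopropene (K2CO3, acetone) to tert-butyl 2-(2-bromoprop-2-en-1-yl)-5-[(tert-butyldiphenylsilyl)oxy]-2-methyl-3-oxopentanoate F2. Zinc insertion into F1 would give [(2R)-2-methyl-10-phenyldecyl]zinc iodide F3. Negishi coupling of F3 with F2 under PdCl2(dppf) catalysis would give tert-butyl 5-[(tert-butyldiphenylsilyl)oxy]-2-methyl-2-[(4R)-4-methyl-2-methylidene-12-phenyldodecyl]-3-oxopentanoate F4. Mukaiyama–Isayama hydroperoxysilylation of F4 (Co(acac)2, dioxygen, Et3SiH) would give tert-butyl 5-[(tert-butyldiphenylsilyl)oxy]-2-{(4R)-2,4-dimethyl-12-phenyl-2-[(triethylsilyl)peroxy]dodecyl}-2-methyl-3-oxopentanoate F5. Mild acidic desilylation (AcOH, THF, water) should release hydroperoxide 14, which closes to 15, where the fallback comes back to the route.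

Step 7. Instead of ring opening and decarboxylation, the protonated peroxyhemiketal may undergo Criegee- or Hock-type heterolysis of the O–O bond. Alternatively the silyl ether may be lost, and the freed alcohol may lactonise onto the C4 acid and block decarboxylation. The fallback replaces the acid-labile ester by a fluoride-labile one. It sets out from aldehyde 10 and alkene 8. Propanoyl chloride and 2-(trimethylsilyl)ethanol would give 2-(trimethylsilyl)ethyl propanoate F6. Aldol addition of its lithium enolate to 10 would give 2-(trimethylsilyl)ethyl 5-[(tert-butyldiphenylsilyl)oxy]-3-hydroxy-2-methylpentanoate F7. Dess–Martin oxidation would give 2-(trimethylsilyl)ethyl 5-[(tert-butyldiphenylsilyl)oxy]-2-methyl-3-oxopentanoate F8. The Mn(OAc)3/dioxygen reaction of F8 with 8 would give 2-(trimethylsilyl)ethyl 3-{2-[(tert-butyldiphenylsilyl)oxy]ethyl}-3-hydroxy-4,6-dimethyl-6-[(2R)-2-methyl-10-phenyldecyl]-1,2-dioxane-4-carboxylate F9. Excess TBAF in THF should cleave both silyl groups without strong acid, and buffering with AcOH at 40 °C should bring about decarboxylation. After the same separation of isomers this comes back to the route at 18.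

Step 9. The intermediate β-peroxyhemiketal aldehyde may ring-open to an enolised 1,3-keto aldehyde that stalls or is over-oxidised, and the product, a masked β-keto acid, may decarboxylate. The fallback locks the ring before the oxidation. It sets out from 18, which with MeOH and pyridinium p-toluenesulfonate would give 2-{(3S,4R,6S)-3-methoxy-4,6-dimethyl-6-[(2R)-2-methyl-10-phenyldecyl]-1,2-dioxan-3-yl}ethan-1-ol F10. Its oxidation (TEMPO, PhI(OAc)2) would give 2-{(3S,4R,6S)-3-methoxy-4,6-dimethyl-6-[(2R)-2-methyl-10-phenyldecyl]-1,2-dioxan-3-yl}acetic acid F11. Hydrolysis of the methyl peroxyketal in aqueous acid (TFA, THF, water) through the peroxycarbenium ion should return the axial hemiketal and come back to the route at 19.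

**Further compounds**

F1 | step 6 | [(9R)-10-iodo-9-methyldecyl]benzene | C[C@H](CCCCCCCCc1ccccc1)CI
F2 | step 6 | tert-butyl 2-(2-bromoprop-2-en-1-yl)-5-[(tert-butyldiphenylsilyl)oxy]-2-methyl-3-oxopentanoate | CC(CC(Br)=C)(C(=O)OC(C)(C)C)C(=O)CCO[Si](c1ccccc1)(c1ccccc1)C(C)(C)C
F3 | step 6 | [(2R)-2-methyl-10-phenyldecyl]zinc iodide | C[C@H](CCCCCCCCc1ccccc1)C[Zn]I
F4 | step 6 | tert-butyl 5-[(tert-butyldiphenylsilyl)oxy]-2-methyl-2-[(4R)-4-methyl-2-methylidene-12-phenyldodecyl]-3-oxopentanoate | C[C@H](CCCCCCCCc1ccccc1)CC(=C)CC(C)(C(=O)OC(C)(C)C)C(=O)CCO[Si](c1ccccc1)(c1ccccc1)C(C)(C)C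
F5 | step 6 | tert-butyl 5-[(tert-butyldiphenylsilyl)oxy]-2-{(4R)-2,4-dimethyl-12-phenyl-2-[(triethylsilyl)peroxy]dodecyl}-2-methyl-3-oxopentanoate | C[C@H](CCCCCCCCc1ccccc1)CC(C)(OO[Si](CC)(CC)CC)CC(C)(C(=O)OC(C)(C)C)C(=O)CCO[Si](c1ccccc1)(c1ccccc1)C(C)(C)C
F6 | step 7 | 2-(trimethylsilyl)ethyl propanoate | CCC(=O)OCC[Si](C)(C)C
F7 | step 7 | 2-(trimethylsilyl)ethyl 5-[(tert-butyldiphenylsilyl)oxy]-3-hydroxy-2-methylpentanoate | CC(C(=O)OCC[Si](C)(C)C)C(O)CCO[Si](c1ccccc1)(c1ccccc1)C(C)(C)C
F8 | step 7 | 2-(trimethylsilyl)ethyl 5-[(tert-butyldiphenylsilyl)oxy]-2-methyl-3-oxopentanoate | CC(C(=O)OCC[Si](C)(C)C)C(=O)CCO[Si](c1ccccc1)(c1ccccc1)C(C)(C)C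
F9 | step 7 | 2-(trimethylsilyl)ethyl 3-{2-[(tert-butyldiphenylsilyl)oxy]ethyl}-3-hydroxy-4,6-dimethyl-6-[(2R)-2-methyl-10-phenyldecyl]-1,2-dioxane-4-carboxylate | C[C@H](CCCCCCCCc1ccccc1)CC1(C)CC(C)(C(=O)OCC[Si](C)(C)C)C(O)(CCO[Si](c2ccccc2)(c2ccccc2)C(C)(C)C)OO1
F10 | step 9 | 2-{(3S,4R,6S)-3-methoxy-4,6-dimethyl-6-[(2R)-2-methyl-10-phenyldecyl]-1,2-dioxan-3-yl}ethan-1-ol | C[C@H](CCCCCCCCc1ccccc1)C[C@@]1(C)C[C@@H](C)[C@](OC)(CCO)OO1
F11 | step 9 | 2-{(3S,4R,6S)-3-methoxy-4,6-dimethyl-6-[(2R)-2-methyl-10-phenyldecyl]-1,2-dioxan-3-yl}acetic acid | C[C@H](CCCCCCCCc1ccccc1)C[C@@]1(C)C[C@@H](C)[C@](OC)(CC(=O)O)OO1
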